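The numbers in the tables are simulated for substances that don't exist.

You expect the intermediate to keep climbing as long as the target climbs, and that is the trap: between 12.0 min and 25.0 min the intermediate falls while the target rises. Your flask holds substrate at 0.20 M, solid reagent at 2.00 equiv, free catalyst at 15 mol% and second catalyst at 0.05 mol%, so substrate is the limiting reagent, and I write its balance.

1. time, not beyond 2.0 h, at which the flask holds most intermediate
2. the amount of intermediate, in percent of the substrate charged, at that time

- north-east (time / min: intermediate / %, target / %): 3.00: 18.0, 0.7; 6.00: 26.1, 1.9; 12.0: 28.6, 7.3; 25.0: 25.8, 20.2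
- east (time / min: intermediate / %, target / %): 3.00: 24.1, 0; 8.00: 30.8, 4.9; 25.0: 26.9, 20.4; 80.0: 9.2, 63.4

(scatter of a reading: 0.5 percentage points)

- solid, in amounts per volume of the solution: solid reagent
- at the start none of the solid reagent is in solution

Intermediate plus target is the part of the spent substrate that these readings show. I call the growth of that sum the feed F and the growth of target the drain D, so the intermediate grows by F − D and tops out where F meets D. The drain D, target gained per hour between the last two readings, is 0.119 M h⁻¹. F is 0.158 M h⁻¹ between 6.00 min and 12.0 min, above D, then 0.0932 M h⁻¹ up to 25.0 min, below D. A straight line between the midpoints of those intervals crosses D at 0.245 h, so that is my time, with a top a little above the reading of 28.6 %. The east run, at 0.30 M, falls from 26.9 % to 9.2 % by 80.0 min, so I expect no later peak.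

The forecast gives 0.22 h (0.16 h to 0.29 h) and 29 % (28.2 % to 30 %), earlier than my time: “The two rates cross, giving the intermediate maximum, at about 13 min.”

The flask tops out at 29.3 % at 0.189 h, earlier than my crossing.

    substrate + free catalyst ⇌ free catalyst + intermediate (K = 0.570, k = 0.0482 L mol⁻¹ s⁻¹)
    substrate + partner → uncatalysed product (k = 0.00288 L mol⁻¹ s⁻¹)
    partner + second catalyst + intermediate → second catalyst + target (k = 288 L² mol⁻² s⁻¹)
    solid reagent ⇌ partner, rate k4*(cs4 - [partner]) while solid is left; crystals form when [partner] > cs4 (solubility = 0.100 M, k = 5.95 × 10⁻⁴ s⁻¹)

The top is flat: 28.9 % still stands at 0.236 h. At 0.189 h the flask also holds uncatalysed product at 1.75 %, which my sum of intermediate and target does not count. Carried on from 6.31 % target at 0.189 h, D gives 24.8 % target at 30 min, and this flask read at that time holds 25.3 %.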